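**Plan**
1. Retrosynthetic cuts: the four ArO–CH2OMe bonds; the C2–C1' bond joining ring B to ring C (chromone plus arylboronic acid); O1–C2 and C2–C3 of ring C (2-hydroxyacetophenone plus one formyl carbon); the C2''–C3'' bond of the C8 side chain (key step); the C8–C1'' bond (C-prenylation of phloroacetophenone).
2. Enabling feature: in the C8 side chain the stereocentre C2'' lies between the benzylic C1''H2 and an isopropenyl group and bears the CH2CH2C(CH3)=CH2 arm. This is the pattern an (E)-4-chloro-3-methylbut-2-enyl group on ring A gives when a C5 nucleophile enters at its olefinic CH with allylic shift (SN2').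
3. Forward order: ring A is bought and prenylated at the future C8; the prenyl group is oxidised at its E-methyl, chlorinated and branched by the copper-catalysed SN2' alkylation, which completes the C10 chain; ring C is then closed as a chromone through the one free phenol; ring B is attached last at C2; the MOM ethers come off at the end.
4. Stereochemistry: (R)-C2'' comes from the chiral phosphoramidite–copper catalyst acting on the E-alkene; (S)-C2 comes from the chiral diene–rhodium catalyst in the 1,4-arylation; the centres are remote and each is set by its own catalyst.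

Key step: step 8

Assumption: side-chain locants are C1'' (benzylic CH2), C2'' (stereocentre), C3''–C4'' (CH2CH2), C5''(=C6''H2)C7''H3 and C8''(=C9''H2)C10''H3 (isopropenyl); the ligand antipodes used in steps 8 and 13 are those expected to give (R)-C2'' and (S)-C2, and the mirror-image ligand would be used if a trial run showed the opposite sense.

**Route**

Step 1
Reactants: 1 2,4,6-trihydroxyacetophenone; 2 prenyl bromide (1-bromo-3-methylbut-2-ene)
Product: 3 1-[2,4,6-trihydroxy-3-(3-methylbut-2-en-1-yl)phenyl]ethan-1-one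
Conditions: DBU (1.1 equiv), THF, 0 °C → rt, 1 in excess over 2
Reagents that add atoms: none
Why: Base-mediated C-alkylation (C-prenylation) of the phloroglucinol-type phenoxide, in which the ring carbon between two hydroxyl groups is the most nucleophilic carbon of the ambident anion, the two free ring positions are equivalent so only one mono-C-prenyl isomer can form, and the excess of 1 limits double prenylation.

Step 2
Reactants: 3 1-[2,4,6-trihydroxy-3-(3-methylbut-2-en-1-yl)phenyl]ethan-1-one
Product: 4 1-[2-hydroxy-4,6-bis(methoxymethoxy)-3-(3-methylbut-2-en-1-yl)phenyl]ethan-1-one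
Conditions: MOMCl (2.2 equiv), i-Pr2NEt (3 equiv), CH2Cl2, 0 °C → rt
Reagents that add atoms: chloromethyl methyl ether, COCCl
Why: Williamson-type O-alkylation in which the 4-OH and the unhindered 6-OH are etherified while the 2-OH, flanked by the prenyl group and hydrogen-bonded to the acetyl oxygen, should stay free, which later places the side chain at C8 of the chromone.

Step 3
Reactants: 4 1-[2-hydroxy-4,6-bis(methoxymethoxy)-3-(3-methylbut-2-en-1-yl)phenyl]ethan-1-one
Product: 5 1-[2-(tert-butyldimethylsilyloxy)-4,6-bis(methoxymethoxy)-3-(3-methylbut-2-en-1-yl)phenyl]ethan-1-one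
Conditions: TBSOTf (1.2 equiv), 2,6-lutidine (2 equiv), CH2Cl2, −78 → 0 °C
Reagents that add atoms: tert-butyldimethylsilyl trifluoromethanesulfonate, CC(C)(C)[Si](C)(C)OS(=O)(=O)C(F)(F)F
Why: O-Silylation of a hindered, chelated phenol with a silyl triflate, in which 2,6-lutidine is too weak a base to enolise the acetyl group and the MOM acetals tolerate the buffered triflate at or below 0 °C, so that the phenol is masked before the oxidation and halide chemistry that follow.

Step 4
Reactants: 5 1-[2-(tert-butyldimethylsilyloxy)-4,6-bis(methoxymethoxy)-3-(3-methylbut-2-en-1-yl)phenyl]ethan-1-one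
Product: 6 1-[2-(tert-butyldimethylsilyloxy)-3-[(2E)-4-hydroxy-3-methylbut-2-en-1-yl]-4,6-bis(methoxymethoxy)phenyl]ethan-1-one
Conditions: SeO2 (0.3 equiv), t-BuOOH (3 equiv, decane solution), salicylic acid (0.1 equiv), CH2Cl2, 0 °C → rt, stopped before over-oxidation
Reagents that add atoms: selenium dioxide (oxygen carrier), O=[Se]=O; tert-butyl hydroperoxide (terminal oxygen source), CC(C)(C)OO
Why: Riley-type allylic oxidation with catalytic SeO2, in which the ene reaction at the trisubstituted alkene and the following [2,3]-sigmatropic shift hydroxylate the E-methyl group selectively, so the (E)-allylic alcohol should result while the aryl methyl ketone, which needs heat to react with SeO2, is left alone.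

Step 5
Reactants: 6 1-[2-(tert-butyldimethylsilyloxy)-3-[(2E)-4-hydroxy-3-methylbut-2-en-1-yl]-4,6-bis(methoxymethoxy)phenyl]ethan-1-one
Product: 7 1-[2-(tert-butyldimethylsilyloxy)-3-[(2E)-4-chloro-3-methylbut-2-en-1-yl]-4,6-bis(methoxymethoxy)phenyl]ethan-1-one
Conditions: NCS (1.2 equiv) and Me2S (1.5 equiv) premixed in CH2Cl2, −20 °C; then 6, −20 → 0 °C
Reagents that add atoms: N-chlorosuccinimide, O=C1CCC(=O)N1Cl
Why: Corey–Kim chlorination, in which the alkoxysulfonium salt of the primary allylic alcohol is displaced by chloride at the primary carbon without allylic transposition so the E geometry is kept, and premixing NCS with excess Me2S leaves no electrophilic chlorine for the electron-rich ring.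

Step 6
Reactants: 7 1-[2-(tert-butyldimethylsilyloxy)-3-[(2E)-4-chloro-3-methylbut-2-en-1-yl]-4,6-bis(methoxymethoxy)phenyl]ethan-1-one
Product: 8 1-(tert-butyldimethylsilyloxy)-1-[2-(tert-butyldimethylsilyloxy)-3-[(2E)-4-chloro-3-methylbut-2-en-1-yl]-4,6-bis(methoxymethoxy)phenyl]ethene
Conditions: TBSOTf (1.3 equiv), i-Pr2NEt (2 equiv), CH2Cl2, −78 → 0 °C; filtration through Et3N-deactivated silica
Reagents that add atoms: tert-butyldimethylsilyl trifluoromethanesulfonate, CC(C)(C)[Si](C)(C)OS(=O)(=O)C(F)(F)F
Why: Silyl enol ether formation by soft enolisation of the methyl ketone with a silyl triflate and a hindered amine, which is too bulky to quaternise the allylic chloride and leaves the aryl silyl ether and the MOM acetals untouched at low temperature.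

Step 7
Reactants: 9 4-bromo-2-methylbut-1-ene
Product: 10 (3-methylbut-3-en-1-yl)magnesium bromide
Conditions: Mg turnings, Et2O, 35 °C, used as a titrated solution
Reagents that add atoms: magnesium, [Mg]
Why: Grignard formation by insertion of magnesium into the primary C–Br bond, which should give a homoallylic reagent that is stable in ether.

Step 8
Reactants: 8 1-(tert-butyldimethylsilyloxy)-1-[2-(tert-butyldimethylsilyloxy)-3-[(2E)-4-chloro-3-methylbut-2-en-1-yl]-4,6-bis(methoxymethoxy)phenyl]ethene; 10 (3-methylbut-3-en-1-yl)magnesium bromide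
Product: 11 1-(tert-butyldimethylsilyloxy)-1-[2-(tert-butyldimethylsilyloxy)-4,6-bis(methoxymethoxy)-3-[(2R)-5-methyl-2-(prop-1-en-2-yl)hex-5-en-1-yl]phenyl]ethene
Conditions: Cu(O2CC4H3S) (copper thiophene-2-carboxylate, monovalent copper, 3 mol %), BINOL-derived phosphoramidite with a bis[1-(2-methoxyphenyl)ethyl]amino group (3.3 mol %), CH2Cl2, −78 °C; 10 (1.3 equiv in Et2O) added over 2 h
Reagents that add atoms: none
Why: Transmetalation of 10 to the ligated monovalent copper gives a chiral alkylcopper species that attacks the (E)-allylic chloride anti-SN2' at its olefinic CH (C2''), and the resulting sigma-allyl trivalent copper intermediate reductively eliminates faster than it isomerises, so the C2''–C3'' bond forms and the double bond moves to C8''=C9'' (the isopropenyl group). The closest known reaction type is the copper/phosphoramidite-catalysed enantioselective allylic alkylation of 2-methyl-substituted (E)-allylic chlorides with primary alkyl Grignard reagents, which gives tertiary centres beside a 1,1-disubstituted alkene; here it is applied to a more hindered benzyl-substituted member of that class. No ring is closed in this step. The new C2'' stereocentre is set by the chiral phosphoramidite on copper, which selects one enantiotopic face of the geometrically pure E-alkene, and the ligand antipode that leads to (R) is used. The step needs gamma over alpha regioselectivity and enantioface selectivity: the 2-methyl substituent, the chloride leaving group, CH2Cl2 at −78 °C and slow addition of 10 (no build-up of free Grignard reagent that would attack alpha without the ligand) secure the first, and the single alkene geometry inherited from the SeO2 oxidation secures the second. Because the phenol is a silyl ether and the ketone a silyl enol ether, the allylic chloride is the only electrophile and no acidic proton consumes 10, while the MOM acetals and silyl groups are inert to Grignard and copper species at −78 °C.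

Step 9
Reactants: 11 1-(tert-butyldimethylsilyloxy)-1-[2-(tert-butyldimethylsilyloxy)-4,6-bis(methoxymethoxy)-3-[(2R)-5-methyl-2-(prop-1-en-2-yl)hex-5-en-1-yl]phenyl]ethene
Product: 12 1-[2-hydroxy-4,6-bis(methoxymethoxy)-3-[(2R)-5-methyl-2-(prop-1-en-2-yl)hex-5-en-1-yl]phenyl]ethan-1-one
Conditions: TBAF (2.2 equiv), AcOH (2.2 equiv), THF, 0 °C
Reagents that add atoms: none
Why: Fluoride-mediated desilylation in which both Si–O bonds are cleaved and acetic acid protonates the aryloxide and the enolate to the chelated phenol and the methyl ketone, while the buffered medium leaves the MOM acetals, both alkenes and the C2'' centre (not alpha to the carbonyl) untouched.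

Step 10
Reactants: 12 1-[2-hydroxy-4,6-bis(methoxymethoxy)-3-[(2R)-5-methyl-2-(prop-1-en-2-yl)hex-5-en-1-yl]phenyl]ethan-1-one
Product: 14 5,7-bis(methoxymethoxy)-8-[(2R)-5-methyl-2-(prop-1-en-2-yl)hex-5-en-1-yl]-4H-chromen-4-one, via enaminone 13 (not isolated)
Conditions: Me2NCH(OMe)2 (3 equiv), toluene, 95 °C; evaporation; then AcOH/toluene 1:4, 60 °C
Reagents that add atoms: N,N-dimethylformamide dimethyl acetal, COC(OC)N(C)C
Why: Chromone synthesis through an enaminone, in which condensation of the methyl ketone with the amide acetal supplies C2 and acid-promoted 6-endo oxa-Michael addition of the only free phenol with loss of dimethylamine closes ring C, acetic acid being too weak at 60 °C to cleave the MOM acetals or protonate the 1,1-disubstituted alkenes.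

Step 11
Reactants: 15 4-bromoresorcinol
Product: 16 1-bromo-2,4-bis(methoxymethoxy)benzene
Conditions: MOMCl (2.4 equiv), i-Pr2NEt (3 equiv), CH2Cl2, 0 °C → rt
Reagents that add atoms: chloromethyl methyl ether, COCCl
Why: Williamson-type O-alkylation of both phenols, which have no competing site.

Step 12
Reactants: 16 1-bromo-2,4-bis(methoxymethoxy)benzene
Product: 19 [2,4-bis(methoxymethoxy)phenyl]boronic acid, via aryllithium 17 (not isolated), via lithium aryltriisopropoxyborate 18 (not isolated)
Conditions: n-BuLi (1.05 equiv), THF, −78 °C; B(Oi-Pr)3 (1.5 equiv), −78 °C → rt; then H2O, AcOH to pH 6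
Reagents that add atoms: triisopropyl borate, CC(C)OB(OC(C)C)OC(C)C; water, O
Why: Borylation through an aryllithium, in which bromine–lithium exchange at −78 °C is faster than ortho-lithiation between the two MOM ethers, the aryllithium is trapped by the borate ester, and weakly acidic hydrolysis frees the boronic acid without cleaving the MOM acetals.

Step 13
Reactants: 14 5,7-bis(methoxymethoxy)-8-[(2R)-5-methyl-2-(prop-1-en-2-yl)hex-5-en-1-yl]-4H-chromen-4-one; 19 [2,4-bis(methoxymethoxy)phenyl]boronic acid
Product: 20 (2S)-2-[2,4-bis(methoxymethoxy)phenyl]-5,7-bis(methoxymethoxy)-8-[(2R)-5-methyl-2-(prop-1-en-2-yl)hex-5-en-1-yl]-2,3-dihydro-4H-chromen-4-one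
Conditions: [RhCl(C2H4)2]2 (2.5 mol %), (S,S)-2,5-diphenylbicyclo[2.2.2]octa-2,5-diene (5.5 mol %), KOH (0.1 equiv), 19 (3 equiv), 1,4-dioxane/H2O 10:1, 40 °C
Reagents that add atoms: none
Why: Hayashi–Miyaura reaction (asymmetric 1,4-addition of an arylboronic acid to a chromone catalysed by monovalent rhodium), in which the aryl–rhodium species bearing the chiral diene adds to one face of the C2=C3 bond and so sets C2 as S, water protonates the oxa-π-allyl rhodium intermediate, the remote C2'' centre should have no influence, and the isolated 1,1-disubstituted alkenes do not insert.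

Step 14
Reactants: 20 (2S)-2-[2,4-bis(methoxymethoxy)phenyl]-5,7-bis(methoxymethoxy)-8-[(2R)-5-methyl-2-(prop-1-en-2-yl)hex-5-en-1-yl]-2,3-dihydro-4H-chromen-4-one
Product: 21 remangiflavanone B [(2S)-2-(2,4-dihydroxyphenyl)-5,7-dihydroxy-8-[(2R)-5-methyl-2-(prop-1-en-2-yl)hex-5-en-1-yl]-2,3-dihydro-4H-chromen-4-one]
Conditions: 3 M aq. HCl/MeOH 1:10, 40 °C
Reagents that add atoms: none
Why: Acid-catalysed acetal exchange of the four MOM ethers with methanol, as practised on prenylated flavanones, in which the low acid strength and temperature should leave the 1,1-disubstituted alkenes unprotonated and, with no base present, the flavanone should not ring-open, so C2 and C2'' are retained.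

**Compound list**
1 | 2,4,6-trihydroxyacetophenone | CC(=O)c1c(O)cc(O)cc1O | starting material
2 | prenyl bromide (1-bromo-3-methylbut-2-ene) | CC(C)=CCBr | starting material
3 | 1-[2,4,6-trihydroxy-3-(3-methylbut-2-en-1-yl)phenyl]ethan-1-one | CC(=O)c1c(O)cc(O)c(CC=C(C)C)c1O | intermediate
4 | 1-[2-hydroxy-4,6-bis(methoxymethoxy)-3-(3-methylbut-2-en-1-yl)phenyl]ethan-1-one | CC(=O)c1c(O)c(CC=C(C)C)c(OCOC)cc1OCOC | intermediate
5 | 1-[2-(tert-butyldimethylsilyloxy)-4,6-bis(methoxymethoxy)-3-(3-methylbut-2-en-1-yl)phenyl]ethan-1-one | CC(=O)c1c(O[Si](C)(C)C(C)(C)C)c(CC=C(C)C)c(OCOC)cc1OCOC | intermediate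
6 | 1-[2-(tert-butyldimethylsilyloxy)-3-[(2E)-4-hydroxy-3-methylbut-2-en-1-yl]-4,6-bis(methoxymethoxy)phenyl]ethan-1-one | CC(=O)c1c(O[Si](C)(C)C(C)(C)C)c(C/C=C(\C)CO)c(OCOC)cc1OCOC | intermediate
7 | 1-[2-(tert-butyldimethylsilyloxy)-3-[(2E)-4-chloro-3-methylbut-2-en-1-yl]-4,6-bis(methoxymethoxy)phenyl]ethan-1-one | CC(=O)c1c(O[Si](C)(C)C(C)(C)C)c(C/C=C(\C)CCl)c(OCOC)cc1OCOC | intermediate
8 | 1-(tert-butyldimethylsilyloxy)-1-[2-(tert-butyldimethylsilyloxy)-3-[(2E)-4-chloro-3-methylbut-2-en-1-yl]-4,6-bis(methoxymethoxy)phenyl]ethene (TBS enol ether of 7) | C=C(O[Si](C)(C)C(C)(C)C)c1c(O[Si](C)(C)C(C)(C)C)c(C/C=C(\C)CCl)c(OCOC)cc1OCOC | intermediate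
9 | 4-bromo-2-methylbut-1-ene | C=C(C)CCBr | starting material
10 | (3-methylbut-3-en-1-yl)magnesium bromide | C=C(C)CC[Mg]Br | intermediate
11 | 1-(tert-butyldimethylsilyloxy)-1-[2-(tert-butyldimethylsilyloxy)-4,6-bis(methoxymethoxy)-3-[(2R)-5-methyl-2-(prop-1-en-2-yl)hex-5-en-1-yl]phenyl]ethene | C=C(C)CC[C@H](Cc1c(O[Si](C)(C)C(C)(C)C)c(C(=C)O[Si](C)(C)C(C)(C)C)c(OCOC)cc1OCOC)C(=C)C | intermediate
12 | 1-[2-hydroxy-4,6-bis(methoxymethoxy)-3-[(2R)-5-methyl-2-(prop-1-en-2-yl)hex-5-en-1-yl]phenyl]ethan-1-one | C=C(C)CC[C@H](Cc1c(O)c(C(C)=O)c(OCOC)cc1OCOC)C(=C)C | intermediate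
13 | (2E)-3-(dimethylamino)-1-[2-hydroxy-4,6-bis(methoxymethoxy)-3-[(2R)-5-methyl-2-(prop-1-en-2-yl)hex-5-en-1-yl]phenyl]prop-2-en-1-one (enaminone, formed in the flask) | C=C(C)CC[C@H](Cc1c(O)c(C(=O)/C=C/N(C)C)c(OCOC)cc1OCOC)C(=C)C | intermediate
14 | 5,7-bis(methoxymethoxy)-8-[(2R)-5-methyl-2-(prop-1-en-2-yl)hex-5-en-1-yl]-4H-chromen-4-one | C=C(C)CC[C@H](Cc1c(OCOC)cc(OCOC)c2c1OC=CC2=O)C(=C)C | intermediate
15 | 4-bromoresorcinol (4-bromobenzene-1,3-diol) | Oc1ccc(Br)c(O)c1 | starting material
16 | 1-bromo-2,4-bis(methoxymethoxy)benzene | COCOc1ccc(Br)c(OCOC)c1 | intermediate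
17 | [2,4-bis(methoxymethoxy)phenyl]lithium (aryllithium, formed in the flask) | [Li]c1ccc(OCOC)cc1OCOC | intermediate
18 | lithium [2,4-bis(methoxymethoxy)phenyl]triisopropoxyborate (formed in the flask) | [Li+].CC(C)O[B-](OC(C)C)(OC(C)C)c1ccc(OCOC)cc1OCOC | intermediate
19 | [2,4-bis(methoxymethoxy)phenyl]boronic acid | COCOc1ccc(B(O)O)c(OCOC)c1 | intermediate
20 | (2S)-2-[2,4-bis(methoxymethoxy)phenyl]-5,7-bis(methoxymethoxy)-8-[(2R)-5-methyl-2-(prop-1-en-2-yl)hex-5-en-1-yl]-2,3-dihydro-4H-chromen-4-one | C=C(C)CC[C@H](Cc1c(OCOC)cc(OCOC)c2c1O[C@H](c1ccc(OCOC)cc1OCOC)CC2=O)C(=C)C | intermediate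
21 | remangiflavanone B, (2S)-2-(2,4-dihydroxyphenyl)-5,7-dihydroxy-8-[(2R)-5-methyl-2-(prop-1-en-2-yl)hex-5-en-1-yl]-2,3-dihydro-4H-chromen-4-one | C=C(C)CC[C@H](Cc1c(O)cc(O)c2c1O[C@H](c1ccc(O)cc1O)CC2=O)C(=C)C | target

**Totals**
Total step count: 14. Longest linear sequence: 11 steps (steps 1–6, 8, 9, 10, 13, 14); steps 7, 11 and 12 feed in the two side branches.

**Steps most likely to fail**

1. Step 8. The bulky ortho,ortho'-dioxygenated benzyl group and its Lewis-basic MOM and silyloxy neighbours may slow the ligated copper pathway. Alpha substitution to the achiral linear product, or weak enantioface discrimination, could then compete.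
Fallback (reagent-controlled epoxidation and stereospecific substitution instead of catalyst control): it sets out from allylic alcohol 6 and comes back to the route at acetophenone 12. Sharpless asymmetric epoxidation of 6 (Ti(Oi-Pr)4 10 mol %, L-(+)-diethyl tartrate 12 mol %, t-BuOOH, 4 Å molecular sieves, CH2Cl2, −20 °C) should give the (2S,3S)-epoxy alcohol F1. The magnesium dialkylcuprate made from 10 and CuI (copper iodide) in a 2:1 ratio (Et2O/THF, −40 → 0 °C) should open the epoxide at its CH carbon with inversion, because the other epoxide carbon is quaternary and the hindered acetyl group is not attacked by a cuprate; this gives the 1,2-diol F2 with (R)-C2''. 1,1'-Thiocarbonyldiimidazole (toluene, 80 °C) converts F2 into the cyclic thiocarbonate F3. Corey–Winter olefination (P(OMe)3, 110 °C) turns the diol carbons into the isopropenyl group and gives the silyl-protected acetophenone F4. TBAF/AcOH as in step 9 then delivers 12.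

2. Step 13. Carbometalation of the electron-rich, 8-substituted chromone may be slow, so that protodeboronation of the ortho-alkoxy boronic acid overtakes it. Base-induced ring-opening of the product could also erode the C2 configuration.
Fallback (ring C closed from a chalcone instead of arylating a chromone): it sets out from acetophenone 12, with aryl bromide 16 as the source of ring B, and comes back at 20. Bromine–lithium exchange on 16 (n-BuLi, THF, −78 °C) and quenching with DMF gives 2,4-bis(methoxymethoxy)benzaldehyde F5. Claisen–Schmidt condensation of 12 with F5 (KOH, EtOH/H2O, rt) gives the 2'-hydroxychalcone F6. Base-mediated 6-endo oxa-Michael closure (NaOAc, EtOH, reflux) gives 20 together with its (2R) epimer F7, which is removed by preparative HPLC on a chiral stationary phase and can be returned to the equilibration.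

3. Step 14. Protonation of the 1,1-disubstituted alkenes under the acidic conditions could lead to addition of methanol or chloride, or to cyclisation of the 7-OH onto the isopropenyl group to a 2,2-dimethylchroman. Acid-promoted ring-opening could epimerise C2.
Fallback (protecting-group exchange under aprotic conditions, then fluoride, instead of acid solvolysis): it sets out from 20 and comes back at 21. TESOTf with 2,2'-bipyridyl (CH2Cl2, 0 °C → rt) should convert the four aryl MOM ethers directly into silyl ethers, giving the tetrakis(triethylsilyl) ether F8. Buffered fluoride (TBAF/AcOH, THF, 0 °C) then frees the four phenols to give 21 without any protic acid.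

**Further compounds**
F1 | step 8 | 1-[2-(tert-butyldimethylsilyloxy)-3-{[(2S,3S)-3-(hydroxymethyl)-3-methyloxiran-2-yl]methyl}-4,6-bis(methoxymethoxy)phenyl]ethan-1-one | CC(=O)c1c(O[Si](C)(C)C(C)(C)C)c(C[C@@H]2O[C@@]2(C)CO)c(OCOC)cc1OCOC
F2 | step 8 | 1-[2-(tert-butyldimethylsilyloxy)-3-[(2R)-2-[(2R)-1,2-dihydroxypropan-2-yl]-5-methylhex-5-en-1-yl]-4,6-bis(methoxymethoxy)phenyl]ethan-1-one | C=C(C)CC[C@H](Cc1c(O[Si](C)(C)C(C)(C)C)c(C(C)=O)c(OCOC)cc1OCOC)[C@@](C)(O)CO
F3 | step 8 | 1-[2-(tert-butyldimethylsilyloxy)-4,6-bis(methoxymethoxy)-3-[(2R)-5-methyl-2-[(4R)-4-methyl-2-sulfanylidene-1,3-dioxolan-4-yl]hex-5-en-1-yl]phenyl]ethan-1-one | C=C(C)CC[C@H](Cc1c(O[Si](C)(C)C(C)(C)C)c(C(C)=O)c(OCOC)cc1OCOC)[C@]1(C)COC(=S)O1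
F4 | step 8 | 1-[2-(tert-butyldimethylsilyloxy)-4,6-bis(methoxymethoxy)-3-[(2R)-5-methyl-2-(prop-1-en-2-yl)hex-5-en-1-yl]phenyl]ethan-1-one | C=C(C)CC[C@H](Cc1c(O[Si](C)(C)C(C)(C)C)c(C(C)=O)c(OCOC)cc1OCOC)C(=C)C
F5 | step 13 | 2,4-bis(methoxymethoxy)benzaldehyde | COCOc1ccc(C=O)c(OCOC)c1
F6 | step 13 | (2E)-3-[2,4-bis(methoxymethoxy)phenyl]-1-[2-hydroxy-4,6-bis(methoxymethoxy)-3-[(2R)-5-methyl-2-(prop-1-en-2-yl)hex-5-en-1-yl]phenyl]prop-2-en-1-one | C=C(C)CC[C@H](Cc1c(O)c(C(=O)/C=C/c2ccc(OCOC)cc2OCOC)c(OCOC)cc1OCOC)C(=C)C
F7 | step 13 | (2R)-2-[2,4-bis(methoxymethoxy)phenyl]-5,7-bis(methoxymethoxy)-8-[(2R)-5-methyl-2-(prop-1-en-2-yl)hex-5-en-1-yl]-2,3-dihydro-4H-chromen-4-one | C=C(C)CC[C@H](Cc1c(OCOC)cc(OCOC)c2c1O[C@@H](c1ccc(OCOC)cc1OCOC)CC2=O)C(=C)C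
F8 | step 14 | (2S)-2-[2,4-bis(triethylsilyloxy)phenyl]-8-[(2R)-5-methyl-2-(prop-1-en-2-yl)hex-5-en-1-yl]-5,7-bis(triethylsilyloxy)-2,3-dihydro-4H-chromen-4-one | C=C(C)CC[C@H](Cc1c(O[Si](CC)(CC)CC)cc(O[Si](CC)(CC)CC)c2c1O[C@H](c1ccc(O[Si](CC)(CC)CC)cc1O[Si](CC)(CC)CC)CC2=O)C(=C)C
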